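**Retrosynthetic overview**
1. The sulfate comes from the primary alcohol; the furan ring is bought as 3-bromofuran and attached last by B-alkyl Suzuki–Miyaura coupling of a terminal alkene.
2. The side-chain stereocentre comes from an organocatalytic α-allylation of a linear aldehyde, under catalyst control because it is remote from the ring centres.
3. That aldehyde comes from a three-carbon Wittig homologation and hydrogenation of a neopentyl ring aldehyde.
4. Ring B and both ring stereocentres come from an enantioselective Brønsted-acid-catalysed Diels–Alder reaction of 6,6-dimethyl-1-vinylcyclohexene with tiglic aldehyde, followed by an olefin shift into the ring fusion.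
5. Ring order: ring A is carried intact from 2,2-dimethylcyclohexanone, ring B is formed by the Diels–Alder reaction, and the furan is introduced preformed at the end.

Assumptions: the target is taken as the free hydrogen sulfate exactly as drawn (kept cold in solution; this class is normally stored as the sodium salt), and the sense of induction of the new Diels–Alder catalyst, written as (S,S), would be fixed by the first run.

**Step 1**
Reactants: 1 2,2-dimethylcyclohexanone
Product: 3 6,6-dimethylcyclohex-1-en-1-yl trifluoromethanesulfonate, via lithium enolate 2 (not isolated)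
Conditions: LiN(SiMe3)2, THF, −78 °C; then PhNTf2, −78 °C → rt
Reagents that add atoms: N-phenylbis(trifluoromethanesulfonimide), O=S(=O)(N(c1ccccc1)S(=O)(=O)C(F)(F)F)C(F)(F)F
Why: Enol triflate formation; only the CH2 side of the ketone can enolise, so a single achiral enolate is O-sulfonylated.

**Step 2**
Reactants: 3 6,6-dimethylcyclohex-1-en-1-yl trifluoromethanesulfonate; 4 2-ethenyl-4,4,5,5-tetramethyl-1,3,2-dioxaborolane
Product: 5 6,6-dimethyl-1-vinylcyclohex-1-ene
Conditions: PdCl2(dppf) (3 mol %), K3PO4, THF/H2O, 60 °C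
Reagents that add atoms: none
Why: Suzuki–Miyaura coupling of an alkenyl triflate with a vinylboronate is a standard entry to semicyclic 1,3-dienes; no stereocentre is formed.

**Step 3**
Reactants: 5 6,6-dimethyl-1-vinylcyclohex-1-ene; 6 (E)-2-methylbut-2-enal (tiglic aldehyde)
Product: 8 (1R,2S)-1,2,5,5-tetramethyl-1,2,3,4,5,6,7,8-octahydronaphthalene-1-carbaldehyde, via Diels–Alder adduct 7 (not isolated)
Conditions: (S,S)-IDPi (2 mol %), 5 Å MS, CH2Cl2, −40 °C; after full consumption of 6, TfOH (5 mol %), 0 °C → rt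
Reagents that add atoms: none
Why: Proposed new method: a confined, strongly acidic imidodiphosphorimidate (IDPi; two 3,3′-diaryl-BINOL phosphoryl units, N-triflyl groups) protonates the formyl oxygen of the s-trans enal inside its chiral pocket, and the contact ion pair leaves only the 2Si,3Re face open; the diene adds there in an asynchronous ortho-selective [4+2] (vinyl CH2 to the β-carbon first, ring CH to the α-carbon), and suprafacial addition to the E-enal places the two methyls cis and the formyl trans to the C2 methyl, so C1 (R, quaternary) and C2 (S) are set together, while the C8a epimers converge when TfOH moves the trisubstituted C4=C4a alkene to the tetrasubstituted C4a=C8a position; the closest known reaction types are chiral Brønsted-acid Diels–Alder reactions of simple enals, enones and acrylates with cyclopentadiene-type dienes and oxazaborolidinium-catalysed Diels–Alder reactions of α-substituted enals, neither shown for an α,β-dialkyl enal with an unactivated semicyclic diene forming a quaternary centre.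

**Step 4**
Reactants: 8 (1R,2S)-1,2,5,5-tetramethyl-1,2,3,4,5,6,7,8-octahydronaphthalene-1-carbaldehyde; 9 [2-(1,3-dioxolan-2-yl)ethyl]triphenylphosphonium bromide
Product: 11 2-[(2Z)-3-[(1S,2S)-1,2,5,5-tetramethyl-1,2,3,4,5,6,7,8-octahydronaphthalen-1-yl]prop-2-en-1-yl]-1,3-dioxolane, via phosphorus ylide 10 (not isolated)
Conditions: NaN(SiMe3)2, THF, 0 °C; then 8, −78 °C → rt
Reagents that add atoms: none
Why: Wittig olefination with a slim non-stabilised ylide tolerates the non-enolisable neopentyl aldehyde and gives the Z-alkene; the stereocentres are untouched (the C1 descriptor reads S only because the vinyl group outranks C2).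

**Step 5**
Reactants: 11 2-[(2Z)-3-[(1S,2S)-1,2,5,5-tetramethyl-1,2,3,4,5,6,7,8-octahydronaphthalen-1-yl]prop-2-en-1-yl]-1,3-dioxolane
Product: 13 4-[(1R,2S)-1,2,5,5-tetramethyl-1,2,3,4,5,6,7,8-octahydronaphthalen-1-yl]butanal, via saturated dioxolane 12 (not isolated)
Conditions: H2 (1 atm), Pd on carbon (10 wt %), THF, rt; then N2 purge, 1 M aq. HCl, rt
Reagents that add atoms: water, O
Why: Heterogeneous hydrogenation reduces the disubstituted alkene while the tetrasubstituted ring alkene is inert at 1 atm, and mild acetal hydrolysis then frees the aldehyde without touching the stereocentres.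

**Step 6**
Reactants: 13 4-[(1R,2S)-1,2,5,5-tetramethyl-1,2,3,4,5,6,7,8-octahydronaphthalen-1-yl]butanal; 14 allyltrimethylsilane
Product: 16 (2S)-2-{2-[(1R,2S)-1,2,5,5-tetramethyl-1,2,3,4,5,6,7,8-octahydronaphthalen-1-yl]ethyl}pent-4-en-1-ol, via allylated aldehyde 15 (not isolated)
Conditions: (2R,5R)-5-benzyl-2-tert-butyl-3-methylimidazolidin-4-one·TFA (20 mol %), allyltrimethylsilane (5 equiv), (NH4)2Ce(NO3)6 (2.2 equiv), NaHCO3, DME, −20 °C; then NaBH4 (excess), MeOH, −20 → 0 °C
Reagents that add atoms: none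
Why: Organo-SOMO α-allylation, in which the enamine is oxidised to a 3π-electron radical cation held away from the tert-butyl group, the benzyl group blocks one face and the allylsilane adds to the other to set the side-chain centre as 2S under catalyst control, and immediate NaBH4 reduction prevents epimerisation.

**Step 7**
Reactants: 16 (2S)-2-{2-[(1R,2S)-1,2,5,5-tetramethyl-1,2,3,4,5,6,7,8-octahydronaphthalen-1-yl]ethyl}pent-4-en-1-ol; 17 3-bromofuran
Product: 19 (2R)-5-(furan-3-yl)-2-{2-[(1R,2S)-1,2,5,5-tetramethyl-1,2,3,4,5,6,7,8-octahydronaphthalen-1-yl]ethyl}pentan-1-ol, via alkylborane 18 (not isolated)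
Conditions: 9-BBN (2.5 equiv), THF, 0 °C → rt; then 3-bromofuran, PdCl2(dppf) (5 mol %), 3 M aq. K3PO4, DMF, 50 °C
Reagents that add atoms: none
Why: 9-BBN hydroborates only the monosubstituted alkene (anti-Markovnikov; the hydroxyl is merely tied up as a borinate and the tetrasubstituted alkene is inert), and the B-alkyl Suzuki–Miyaura coupling joins the chain to furan C3 without touching the stereocentre, whose descriptor becomes R by priority change only.

**Step 8**
Reactants: 19 (2R)-5-(furan-3-yl)-2-{2-[(1R,2S)-1,2,5,5-tetramethyl-1,2,3,4,5,6,7,8-octahydronaphthalen-1-yl]ethyl}pentan-1-ol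
Product: 21 (2R)-5-(furan-3-yl)-2-{2-[(1R,2S)-1,2,5,5-tetramethyl-1,2,3,4,5,6,7,8-octahydronaphthalen-1-yl]ethyl}pentyl hydrogen sulfate, via pyridinium sulfate 20 (not isolated)
Conditions: SO3·pyridine (2 equiv), pyridine, 0 °C → rt; then sulfonic acid cation-exchange resin (H+ form), MeOH/H2O, 0 °C
Reagents that add atoms: sulfur trioxide pyridine complex, O=S(=O)([O-])[n+]1ccccc1
Why: O-Sulfation of a primary alcohol with the SO3·pyridine complex is much faster at room temperature than C-sulfonation of the furan or attack on the hindered alkene, and cation exchange liberates the hydrogen sulfate.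

**Compound list**
1 | 2,2-dimethylcyclohexanone | CC1(C)CCCCC1=O | starting material
2 | lithium 6,6-dimethylcyclohex-1-en-1-olate | [Li+].CC1(C)CCCC=C1[O-] | intermediate
3 | 6,6-dimethylcyclohex-1-en-1-yl trifluoromethanesulfonate | CC1(C)CCCC=C1OS(=O)(=O)C(F)(F)F | intermediate
4 | 2-ethenyl-4,4,5,5-tetramethyl-1,3,2-dioxaborolane | C=CB1OC(C)(C)C(C)(C)O1 | starting material
5 | 6,6-dimethyl-1-vinylcyclohex-1-ene | C=CC1=CCCCC1(C)C | intermediate
6 | (E)-2-methylbut-2-enal | C/C=C(\C)C=O | starting material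
7 | (1R,2S)-1,2,5,5-tetramethyl-1,2,3,5,6,7,8,8a-octahydronaphthalene-1-carbaldehyde (both C8a epimers) | C[C@H]1CC=C2C(CCCC2(C)C)[C@]1(C)C=O | intermediate
8 | (1R,2S)-1,2,5,5-tetramethyl-1,2,3,4,5,6,7,8-octahydronaphthalene-1-carbaldehyde | C[C@H]1CCC2=C(CCCC2(C)C)[C@]1(C)C=O | intermediate
9 | [2-(1,3-dioxolan-2-yl)ethyl]triphenylphosphonium bromide | [Br-].C1COC(CC[P+](c2ccccc2)(c2ccccc2)c2ccccc2)O1 | starting material
10 | [2-(1,3-dioxolan-2-yl)ethylidene]triphenyl-λ5-phosphane | C(=P(c1ccccc1)(c1ccccc1)c1ccccc1)CC1OCCO1 | intermediate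
11 | 2-[(2Z)-3-[(1S,2S)-1,2,5,5-tetramethyl-1,2,3,4,5,6,7,8-octahydronaphthalen-1-yl]prop-2-en-1-yl]-1,3-dioxolane | C[C@H]1CCC2=C(CCCC2(C)C)[C@]1(C)/C=C\CC1OCCO1 | intermediate
12 | 2-{3-[(1R,2S)-1,2,5,5-tetramethyl-1,2,3,4,5,6,7,8-octahydronaphthalen-1-yl]propyl}-1,3-dioxolane | C[C@H]1CCC2=C(CCCC2(C)C)[C@]1(C)CCCC1OCCO1 | intermediate
13 | 4-[(1R,2S)-1,2,5,5-tetramethyl-1,2,3,4,5,6,7,8-octahydronaphthalen-1-yl]butanal | C[C@H]1CCC2=C(CCCC2(C)C)[C@]1(C)CCCC=O | intermediate
14 | allyltrimethylsilane | C=CC[Si](C)(C)C | starting material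
15 | (2S)-2-{2-[(1R,2S)-1,2,5,5-tetramethyl-1,2,3,4,5,6,7,8-octahydronaphthalen-1-yl]ethyl}pent-4-enal | C[C@H]1CCC2=C(CCCC2(C)C)[C@]1(C)CC[C@@H](CC=C)C=O | intermediate
16 | (2S)-2-{2-[(1R,2S)-1,2,5,5-tetramethyl-1,2,3,4,5,6,7,8-octahydronaphthalen-1-yl]ethyl}pent-4-en-1-ol | C[C@H]1CCC2=C(CCCC2(C)C)[C@]1(C)CC[C@@H](CC=C)CO | intermediate
17 | 3-bromofuran | Brc1ccoc1 | starting material
18 | 9-{[(2R)-5-(9-borabicyclo[3.3.1]nonan-9-yl)-2-{2-[(1R,2S)-1,2,5,5-tetramethyl-1,2,3,4,5,6,7,8-octahydronaphthalen-1-yl]ethyl}pentyl]oxy}-9-borabicyclo[3.3.1]nonane | C[C@H]1CCC2=C(CCCC2(C)C)[C@]1(C)CC[C@@H](CCCB3C4CCCC3CCC4)COB3C4CCCC3CCC4 | intermediate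
19 | (2R)-5-(furan-3-yl)-2-{2-[(1R,2S)-1,2,5,5-tetramethyl-1,2,3,4,5,6,7,8-octahydronaphthalen-1-yl]ethyl}pentan-1-ol | C[C@H]1CCC2=C(CCCC2(C)C)[C@]1(C)CC[C@@H](CCCc1ccoc1)CO | intermediate
20 | pyridinium (2R)-5-(furan-3-yl)-2-{2-[(1R,2S)-1,2,5,5-tetramethyl-1,2,3,4,5,6,7,8-octahydronaphthalen-1-yl]ethyl}pentyl sulfate | C[C@H]1CCC2=C(CCCC2(C)C)[C@]1(C)CC[C@@H](CCCc1ccoc1)COS(=O)(=O)[O-].c1cc[nH+]cc1 | intermediate
21 | (2R)-5-(furan-3-yl)-2-{2-[(1R,2S)-1,2,5,5-tetramethyl-1,2,3,4,5,6,7,8-octahydronaphthalen-1-yl]ethyl}pentyl hydrogen sulfate | C[C@H]1CCC2=C(CCCC2(C)C)[C@]1(C)CC[C@@H](CCCc1ccoc1)COS(=O)(=O)O | target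

**Totals**
Total step count: 8. Longest linear sequence: 8 (fully linear; all other building blocks are bought).

**Three steps most likely to fail**

Step 3 (the proposed new Diels–Alder). Likely failure modes are low turnover with the hindered trisubstituted enal, competing hetero-Diels–Alder at the formyl group, or acid-induced oligomerisation of the diene. The fallback sets out from 5 and 6 and comes back at 7, which is then isomerised to 8 with TfOH as in the main step. It replaces Brønsted-acid ion-pair catalysis by chiral Lewis-acid catalysis: a triflimide-activated B-(o-tolyl)oxazaborolidine derived from diphenylprolinol (10–20 mol %, CH2Cl2, −78 → −20 °C). This is an established catalyst class for Diels–Alder reactions of α-substituted enals. It binds the formyl group at boron with a supporting formyl C–H···O contact and exposes one face of the s-trans enal. The detour forms no compound outside the list (entry F0).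

Step 6 (radical-cation α-allylation). The electrophilic radical cation could be trapped intramolecularly by the tetrasubstituted ring alkene (five- or six-membered ring closure), or (NH4)2Ce(NO3)6 could oxidise that alkene. The fallback sets out from 13 and comes back at 19, using closed-shell enamine catalysis instead.
- α-Hydroxymethylation of 13 (aqueous formaldehyde, (S)-α,α-diphenylprolinol trimethylsilyl ether 10 mol %, pH 7 phosphate buffer, toluene, rt) gives (2R)-2-(hydroxymethyl)-4-[(1R,2S)-1,2,5,5-tetramethyl-1,2,3,4,5,6,7,8-octahydronaphthalen-1-yl]butanal F1.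
- [2-(Furan-3-yl)ethyl]triphenylphosphonium bromide F2 is made from 3-(2-bromoethyl)furan and PPh3 in MeCN at reflux. NaN(SiMe3)2 in THF converts it to [2-(furan-3-yl)ethylidene]triphenyl-λ5-phosphane F3.
- Crude F1 is added at −78 °C to 2.5 equiv of F3 and gives (2S,3Z)-5-(furan-3-yl)-2-{2-[(1R,2S)-1,2,5,5-tetramethyl-1,2,3,4,5,6,7,8-octahydronaphthalen-1-yl]ethyl}pent-3-en-1-ol F4.
- Diimide (2-nitrobenzenesulfonylhydrazide, Et3N, CH2Cl2, rt) reduces only the disubstituted alkene of F4, leaving furan and ring alkene untouched, and gives 19.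

Step 4 (Wittig on the neopentyl aldehyde). The formyl group sits on a quaternary carbon flanked by a tetrasubstituted alkene and a tertiary centre, so olefination may stall. The fallback sets out from 8 and comes back at 12, which is hydrolysed to 13 as in step 5. It uses carbonyl addition and radical deoxygenation instead of olefination and hydrogenation.
- [2-(1,3-Dioxolan-2-yl)ethyl]magnesium bromide (THF, 0 °C) adds to 8 and gives 3-(1,3-dioxolan-2-yl)-1-[(1R,2S)-1,2,5,5-tetramethyl-1,2,3,4,5,6,7,8-octahydronaphthalen-1-yl]propan-1-ol F5 (both carbinol epimers, which converge).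
- NaH, CS2, then MeI in THF give O-{3-(1,3-dioxolan-2-yl)-1-[(1R,2S)-1,2,5,5-tetramethyl-1,2,3,4,5,6,7,8-octahydronaphthalen-1-yl]propyl} S-methyl carbonodithioate F6.
- Barton–McCombie deoxygenation (Bu3SnH at high concentration to outrun homoallyl radical rearrangement, AIBN, toluene, 90 °C) gives 12.

**Further compounds**
F0 | step 3 | none | none
F1 | step 6 | (2R)-2-(hydroxymethyl)-4-[(1R,2S)-1,2,5,5-tetramethyl-1,2,3,4,5,6,7,8-octahydronaphthalen-1-yl]butanal | C[C@H]1CCC2=C(CCCC2(C)C)[C@]1(C)CC[C@@H](C=O)CO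
F2 | step 6 | [2-(furan-3-yl)ethyl]triphenylphosphonium bromide | [Br-].c1ccc(cc1)[P+](CCc1ccoc1)(c1ccccc1)c1ccccc1
F3 | step 6 | [2-(furan-3-yl)ethylidene]triphenyl-λ5-phosphane | C(=P(c1ccccc1)(c1ccccc1)c1ccccc1)Cc1ccoc1
F4 | step 6 | (2S,3Z)-5-(furan-3-yl)-2-{2-[(1R,2S)-1,2,5,5-tetramethyl-1,2,3,4,5,6,7,8-octahydronaphthalen-1-yl]ethyl}pent-3-en-1-ol | C[C@H]1CCC2=C(CCCC2(C)C)[C@]1(C)CC[C@@H](/C=C\Cc1ccoc1)CO
F5 | step 4 | 3-(1,3-dioxolan-2-yl)-1-[(1R,2S)-1,2,5,5-tetramethyl-1,2,3,4,5,6,7,8-octahydronaphthalen-1-yl]propan-1-ol | C[C@H]1CCC2=C(CCCC2(C)C)[C@]1(C)C(O)CCC1OCCO1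
F6 | step 4 | O-{3-(1,3-dioxolan-2-yl)-1-[(1R,2S)-1,2,5,5-tetramethyl-1,2,3,4,5,6,7,8-octahydronaphthalen-1-yl]propyl} S-methyl carbonodithioate | C[C@H]1CCC2=C(CCCC2(C)C)[C@]1(C)C(OC(=S)SC)CCC1OCCO1
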